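**Retrosynthetic overview**

1. The 2,3-dihydrofuran (O–C15=C14–C13–C16) is opened last to a C13 ethynyl / C16 hydroxymethyl pair (acid-free 5-endo alkynol cycloisomerisation).
2. Key cut: the C7(=O)–C8(OAc)–C9(O) array of ring B is read as a masked oxa-Michael adduct (C9–O is β to the ketone) oxidised at the enolate carbon (C8). Both C–O bonds are removed together to a flat 8-en-7-one carrying a free (13R) tertiary propargylic alcohol on the C11–C12 tether.
3. C13, the only stereocentre that is not relayed, is set by catalytic Sharpless epoxidation of a 2-substituted allyl alcohol; the epoxy alcohol then supplies the alkyne arm (C14≡C15) and the C16–O arm.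
4. The C12–C13 bond comes from a Negishi coupling of a homodrimane iodide with 2-bromoallyl alcohol; rings A/B with C5 and C10 are bought as (+)-sclareolide (Δ8 ester, then C7 allylic oxidation).
5. Ring order: A/B (chiral pool) → spiro-tetrahydrofuran with C8 and C9 (step 10) → dihydrofuran (step 12).

Key step: step 10

**Remarks (assumptions)**

- Labdane numbering is used throughout (C17 = methyl on C8, C20 = methyl on C10); α/β refer to the usual labdane drawing.
- Compound 4 is drawn as the expected major 7β-alcohol; its C7 epimer converges in step 4.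
- Step 7 specifies D-(−)-tartrate on the basis that L-(+)-tartrates convert 2-substituted allyl alcohols into (S)-2-alkylglycidols.

**Route**

Step 1
Reactants: 1 (+)-sclareolide
Product: 2 methyl 13,14,15,16-tetranorlabd-8-en-12-oate
Conditions: conc. H2SO4, MeOH, 65 °C
Reagents that add atoms: methanol (CO)
Why: Acid-mediated E1 opening of the tertiary C8–O lactone bond with Fischer esterification should, under equilibrating conditions, funnel to the thermodynamically preferred tetrasubstituted Δ8(9) alkene, leaving C5 and C10 untouched.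

Step 2
Reactants: 2 methyl 13,14,15,16-tetranorlabd-8-en-12-oate
Product: 3 methyl 7-oxo-13,14,15,16-tetranorlabd-8-en-12-oate
Conditions: CrO3, 3,5-dimethylpyrazole, CH2Cl2, −20 °C
Reagents that add atoms: chromium trioxide (O=[Cr](=O)=O)
Why: Chromium(VI)–pyrazole allylic oxidation should attack the ring allylic methylene C7 in preference to C11, which is deactivated by the adjacent ester, giving the conjugated 8-en-7-one without creating a stereocentre.

Step 3
Reactants: 3 methyl 7-oxo-13,14,15,16-tetranorlabd-8-en-12-oate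
Product: 4 13,14,15,16-tetranorlabd-8-ene-7β,12-diol
Conditions: DIBAL-H (5 equiv), CH2Cl2, −78 → 0 °C
Reagents that add atoms: none
Why: Hydride reduction takes the ester to the primary alcohol and the enone carbonyl to the allylic alcohol by 1,2-addition (axial delivery, mainly 7β-OH), the C7 configuration being erased again in step 4.

Step 4
Reactants: 4 13,14,15,16-tetranorlabd-8-ene-7β,12-diol
Product: 5 12-hydroxy-13,14,15,16-tetranorlabd-8-en-7-one
Conditions: MnO2, CH2Cl2, rt
Reagents that add atoms: none
Why: Manganese dioxide oxidises only the allylic secondary alcohol, restoring the enone and leaving the primary C12 alcohol free.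

Step 5
Reactants: 5 12-hydroxy-13,14,15,16-tetranorlabd-8-en-7-one
Product: 6 12-iodo-13,14,15,16-tetranorlabd-8-en-7-one
Conditions: I2, PPh3, imidazole, CH2Cl2, 0 °C
Reagents that add atoms: iodine (II)
Why: Appel-type iodination converts the unhindered primary alcohol into the iodide by SN2 displacement of the alkoxyphosphonium ion under near-neutral conditions that the enone tolerates.

Step 6
Reactants: 6 12-iodo-13,14,15,16-tetranorlabd-8-en-7-one; 7 2-bromoprop-2-en-1-ol
Product: 9 14-hydroxy-15-norlabda-8,13(16)-dien-7-one, via alkylzinc iodide 8 (not isolated)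
Conditions: Zn, LiCl, THF, 35 °C; then 7, Pd(OAc)2 (2 mol%), SPhos (4 mol%), THF, rt, slow addition
Reagents that add atoms: none
Why: Zinc insertion into the primary C–I bond followed by a Pd-catalysed Negishi sp3–sp2 coupling forms the C12–C13 bond, alkylzinc halides being compatible with the ketone and, under these conditions, with the free hydroxyl of the alkenyl bromide.

Step 7
Reactants: 9 14-hydroxy-15-norlabda-8,13(16)-dien-7-one
Product: 10 (13R)-13,16-epoxy-14-hydroxy-15-norlabd-8-en-7-one
Conditions: Ti(OiPr)4 (10 mol%), D-(−)-diisopropyl tartrate (13 mol%), t-BuOOH, 4 Å MS, CH2Cl2, −20 °C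
Reagents that add atoms: tert-butyl hydroperoxide (CC(C)(C)OO)
Why: Katsuki–Sharpless asymmetric epoxidation of the 2-substituted allylic alcohol sets C13 by reagent control (the remote decalin stereocentres exert no influence), and the electron-poor enone is inert to Ti/TBHP.

Step 8
Reactants: 10 (13R)-13,16-epoxy-14-hydroxy-15-norlabd-8-en-7-one
Product: 12 (13R)-13,16-epoxylabd-8-en-14-yn-7-one, via epoxy aldehyde 11 (not isolated)
Conditions: Dess–Martin periodinane, pyridine, CH2Cl2, 0 °C; then dimethyl (1-diazo-2-oxopropyl)phosphonate, K2CO3, MeOH, 0 °C → rt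
Reagents that add atoms: dimethyl (1-diazo-2-oxopropyl)phosphonate (CC(=O)C(=[N+]=[N-])P(=O)(OC)OC)
Why: Dess–Martin oxidation gives an epoxy aldehyde that cannot epimerise (quaternary α-carbon), and Ohira–Bestmann (Seyferth–Gilbert) homologation converts it into the terminal alkyne without touching the C13–O bond.

Step 9
Reactants: 12 (13R)-13,16-epoxylabd-8-en-14-yn-7-one
Product: 13 (13R)-13-hydroxy-16-(4-methoxyphenoxy)labd-8-en-14-yn-7-one
Conditions: 4-methoxyphenol (3 equiv), Cs2CO3 (0.3 equiv), DMF, 70 °C
Reagents that add atoms: 4-methoxyphenol (COc1ccc(O)cc1)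
Why: Phenoxide opens the 2,2-disubstituted epoxide by SN2 attack at the unsubstituted CH2 (C16), so the C13–O bond and configuration are retained, and the excess phenol protonates the tertiary alkoxide at once so that the enone is not engaged.

Step 10
Reactants: 13 (13R)-13-hydroxy-16-(4-methoxyphenoxy)labd-8-en-14-yn-7-one
Product: 17 (13R)-8β-acetoxy-9α,13-epoxy-16-(4-methoxyphenoxy)labd-14-yn-7-one, via potassium alkoxide 14 (not isolated), via potassium enolate 15 (not isolated), via potassium ketol alkoxide 16 (not isolated)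
Conditions: KHMDS (1.05 equiv), THF (0.01 M), −78 °C; then 2-(phenylsulfonyl)-3-phenyloxaziridine, −78 → −30 °C; then Ac2O, DMAP (cat.), −30 → 0 °C
Reagents that add atoms: 2-(phenylsulfonyl)-3-phenyloxaziridine (O=S(=O)(c1ccccc1)N1OC1c1ccccc1); acetic anhydride (CC(=O)OC(C)=O)
Why: Proposed new method: KHMDS removes only the tertiary propargylic O–H of 13, and alkoxide 14 adds to C9 of the 8-en-7-one in a 5-exo-trig oxa-Michael closure that forms the O–C9 bond of the spiro-tetrahydrofuran and gives the tetrasubstituted C7=C8 enolate 15 regiospecifically, which the N-sulfonyloxaziridine oxidises at C8 to alkoxide 16, acetylated in the same flask; the closest known reaction types are the tandem conjugate addition/oxaziridine enolate hydroxylation and the intramolecular oxa-Michael etherification of enones, not yet combined on a fully substituted enone with a tertiary alkoxide. C9 is set by axial attack of the tethered oxygen on the α-face, anti to the C10 angular methyl as in conjugate additions to Δ1-3-keto steroids, which places the oxygen axial (9α) and C11 equatorial. C8 is set by axial (β) delivery of oxygen to the enolate, anti to the new axial C9–O bond and through a chair-like transition state in which the C17 methyl swings equatorial instead of into a 1,3-diaxial clash with the C10 methyl. C13 is not touched, and C5/C10 come from sclareolide. The step needs addition of the alkoxide to C9 to outrun α′-deprotonation at C6; one equivalent of base at −78 °C, high dilution and the intramolecular five-ring closure should favour enolate 15, and once C8 is quaternary the β-alkoxy ketone can no longer revert by retro-Michael elimination.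

Step 11
Reactants: 17 (13R)-8β-acetoxy-9α,13-epoxy-16-(4-methoxyphenoxy)labd-14-yn-7-one
Product: 18 (13R)-8β-acetoxy-9α,13-epoxy-16-hydroxylabd-14-yn-7-one
Conditions: ceric ammonium nitrate (2.5 equiv), MeCN/H2O 4:1, 0 °C
Reagents that add atoms: none
Why: Oxidative dearylation of the p-methoxyphenyl ether (aryl C–O cleavage via the arene radical cation, releasing benzoquinone) frees the primary C16 alcohol without affecting the tertiary acetate, the ketone, the alkyne or C13.

Step 12
Reactants: 18 (13R)-8β-acetoxy-9α,13-epoxy-16-hydroxylabd-14-yn-7-one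
Product: 19 (13R)-8β-acetoxy-9α,13;15,16-diepoxylabd-14-en-7-one (target)
Conditions: Mo(CO)6 (30 mol%), Et3N, Et2O, hν (350 nm), rt; filtration through Et3N-deactivated silica
Reagents that add atoms: none
Why: Molybdenum-vinylidene-mediated 5-endo cycloisomerisation of the 3-butyn-1-ol unit closes the 2,3-dihydrofuran by O16–C15 bond formation under amine-buffered, acid-free conditions that should preserve the tertiary allylic C13–O9 ether, no stereocentre being formed or touched.

**Compound list**

1 | (+)-sclareolide | O=C1C[C@H]2[C@](C)(O1)CC[C@H]1C(C)(C)CCC[C@]21C | starting material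
2 | methyl 13,14,15,16-tetranorlabd-8-en-12-oate | COC(=O)CC1=C(C)CC[C@H]2C(C)(C)CCC[C@]12C | intermediate
3 | methyl 7-oxo-13,14,15,16-tetranorlabd-8-en-12-oate | COC(=O)CC1=C(C)C(=O)C[C@H]2C(C)(C)CCC[C@]12C | intermediate
4 | 13,14,15,16-tetranorlabd-8-ene-7β,12-diol | OCCC1=C(C)[C@@H](O)C[C@H]2C(C)(C)CCC[C@]12C | intermediate
5 | 12-hydroxy-13,14,15,16-tetranorlabd-8-en-7-one | OCCC1=C(C)C(=O)C[C@H]2C(C)(C)CCC[C@]12C | intermediate
6 | 12-iodo-13,14,15,16-tetranorlabd-8-en-7-one | ICCC1=C(C)C(=O)C[C@H]2C(C)(C)CCC[C@]12C | intermediate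
7 | 2-bromoprop-2-en-1-ol | OCC(Br)=C | starting material
8 | (7-oxo-13,14,15,16-tetranorlabd-8-en-12-yl)zinc iodide | I[Zn]CCC1=C(C)C(=O)C[C@H]2C(C)(C)CCC[C@]12C | intermediate
9 | 14-hydroxy-15-norlabda-8,13(16)-dien-7-one | OCC(=C)CCC1=C(C)C(=O)C[C@H]2C(C)(C)CCC[C@]12C | intermediate
10 | (13R)-13,16-epoxy-14-hydroxy-15-norlabd-8-en-7-one | OC[C@@]1(CO1)CCC1=C(C)C(=O)C[C@H]2C(C)(C)CCC[C@]12C | intermediate
11 | (13S)-13,16-epoxy-7-oxo-15-norlabd-8-en-14-al | O=C[C@@]1(CO1)CCC1=C(C)C(=O)C[C@H]2C(C)(C)CCC[C@]12C | intermediate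
12 | (13R)-13,16-epoxylabd-8-en-14-yn-7-one | C#C[C@@]1(CO1)CCC1=C(C)C(=O)C[C@H]2C(C)(C)CCC[C@]12C | intermediate
13 | (13R)-13-hydroxy-16-(4-methoxyphenoxy)labd-8-en-14-yn-7-one | C#C[C@@](O)(COc3ccc(OC)cc3)CCC1=C(C)C(=O)C[C@H]2C(C)(C)CCC[C@]12C | intermediate
14 | potassium 13-alkoxide of 13 | C#C[C@@]([O-])(COc3ccc(OC)cc3)CCC1=C(C)C(=O)C[C@H]2C(C)(C)CCC[C@]12C.[K+] | intermediate
15 | potassium Δ7(8)-enolate of (13R)-9α,13-epoxy-16-(4-methoxyphenoxy)labd-14-yn-7-one | CC1=C([O-])C[C@H]2C(C)(C)CCC[C@]2(C)[C@@]12CC[C@@](C#C)(COc3ccc(OC)cc3)O2.[K+] | intermediate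
16 | potassium 8β-alkoxide of (13R)-9α,13-epoxy-8β-hydroxy-16-(4-methoxyphenoxy)labd-14-yn-7-one | [O-][C@@]1(C)C(=O)C[C@H]2C(C)(C)CCC[C@]2(C)[C@@]12CC[C@@](C#C)(COc3ccc(OC)cc3)O2.[K+] | intermediate
17 | (13R)-8β-acetoxy-9α,13-epoxy-16-(4-methoxyphenoxy)labd-14-yn-7-one | CC(=O)O[C@@]1(C)C(=O)C[C@H]2C(C)(C)CCC[C@]2(C)[C@@]12CC[C@@](C#C)(COc3ccc(OC)cc3)O2 | intermediate
18 | (13R)-8β-acetoxy-9α,13-epoxy-16-hydroxylabd-14-yn-7-one | CC(=O)O[C@@]1(C)C(=O)C[C@H]2C(C)(C)CCC[C@]2(C)[C@@]12CC[C@@](C#C)(CO)O2 | intermediate
19 | (13R)-8β-acetoxy-9α,13;15,16-diepoxylabd-14-en-7-one | CC(=O)O[C@@]1(C)C(=O)C[C@H]2C(C)(C)CCC[C@]2(C)[C@@]12CC[C@]1(C=COC1)O2 | target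

**Totals**

Total step count: 12. Longest linear sequence: 12 steps (from 1).

**Steps most likely to fail**

Step 10 (Proposed new method). The alkoxide may deprotonate C6 instead of adding to C9, giving a cross-conjugated dienolate that is oxidised at C6. The oxa-Michael may also revert before the enolate is trapped, or oxygen may be delivered to the α-face of the enolate. The fallback uses known chemistry, sets out from 13 and comes back at 17. Luche reduction (NaBH4, CeCl3·7H2O, MeOH, −40 °C) should give the 7β-allylic alcohol (13R)-16-(4-methoxyphenoxy)labd-8-en-14-yne-7β,13-diol F1. Hydroxyl-directed epoxidation (VO(acac)2, t-BuOOH, toluene, 0 °C → rt) should deliver oxygen syn to the 7β-hydroxyl and give (13R)-8β,9β-epoxy-16-(4-methoxyphenoxy)labd-14-yne-7β,13-diol F2. Catalytic camphorsulfonic acid in CH2Cl2 should then trigger 5-exo-tet opening at C9 by the 13-hydroxyl with inversion (trans-diaxial, Fürst–Plattner) to give (13R)-9α,13-epoxy-16-(4-methoxyphenoxy)labd-14-yne-7β,8β-diol F3. Parikh–Doering oxidation of the secondary 7-hydroxyl gives (13R)-9α,13-epoxy-8β-hydroxy-16-(4-methoxyphenoxy)labd-14-yn-7-one F4, and acetylation (Ac2O, DMAP, Et3N, 40 °C) gives 17.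

Step 9. While the epoxide is opened next to the enone, the liberated 13-alkoxide may cyclise onto C9 prematurely and without control, phenoxide may add to the enone, or attack may occur at the alkyne terminus (SN2′) instead of C16. The fallback removes the Michael acceptor for the duration of the opening; it sets out from 12 and comes back at 13. Luche reduction gives (13R)-13,16-epoxylabd-8-en-14-yn-7β-ol F5. Sodium 4-methoxyphenoxide in DMF at 80 °C then opens the epoxide at C16 to give (13R)-16-(4-methoxyphenoxy)labd-8-en-14-yne-7β,13-diol F6 (identical in structure with F1). MnO2 in CH2Cl2 re-oxidises the allylic alcohol to 13.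

Step 12. The tertiary allylic C13–O9 ether of the product may ionise during cyclisation or work-up and aromatise to the 3-substituted furan, or vinylidene formation may stall at the hindered quaternary propargylic centre. The fallback builds the enol ether by lactol dehydration under base; it sets out from 18 and comes back at 19. Hydroboration with dicyclohexylborane (THF, 0 °C) and oxidation with NaBO3·4H2O should give the C15 aldehyde, which closes with the C16 hydroxyl to the lactol (13R)-8β-acetoxy-9α,13;15,16-diepoxy-15-hydroxylabdan-7-one F7 (C15 epimers). MsCl and Et3N (CH2Cl2, 0 → 40 °C) then eliminate the anomeric mesylate to give 19.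

**Further compounds**

F1 | step 10 | (13R)-16-(4-methoxyphenoxy)labd-8-en-14-yne-7β,13-diol | C#C[C@@](O)(COc3ccc(OC)cc3)CCC1=C(C)[C@@H](O)C[C@H]2C(C)(C)CCC[C@]12C
F2 | step 10 | (13R)-8β,9β-epoxy-16-(4-methoxyphenoxy)labd-14-yne-7β,13-diol | C#C[C@@](O)(COc3ccc(OC)cc3)CC[C@@]14O[C@@]4(C)[C@@H](O)C[C@H]2C(C)(C)CCC[C@]12C
F3 | step 10 | (13R)-9α,13-epoxy-16-(4-methoxyphenoxy)labd-14-yne-7β,8β-diol | O[C@@]1(C)[C@@H](O)C[C@H]2C(C)(C)CCC[C@]2(C)[C@@]12CC[C@@](C#C)(COc3ccc(OC)cc3)O2
F4 | step 10 | (13R)-9α,13-epoxy-8β-hydroxy-16-(4-methoxyphenoxy)labd-14-yn-7-one | O[C@@]1(C)C(=O)C[C@H]2C(C)(C)CCC[C@]2(C)[C@@]12CC[C@@](C#C)(COc3ccc(OC)cc3)O2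
F5 | step 9 | (13R)-13,16-epoxylabd-8-en-14-yn-7β-ol | C#C[C@@]1(CO1)CCC1=C(C)[C@@H](O)C[C@H]2C(C)(C)CCC[C@]12C
F6 | step 9 | (13R)-16-(4-methoxyphenoxy)labd-8-en-14-yne-7β,13-diol | C#C[C@@](O)(COc3ccc(OC)cc3)CCC1=C(C)[C@@H](O)C[C@H]2C(C)(C)CCC[C@]12C
F7 | step 12 | (13R)-8β-acetoxy-9α,13;15,16-diepoxy-15-hydroxylabdan-7-one | CC(=O)O[C@@]1(C)C(=O)C[C@H]2C(C)(C)CCC[C@]2(C)[C@@]12CC[C@]1(CC(O)OC1)O2
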